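## Retrosynthetic overview

- The hydroxy-methoxy-quinone is unmasked last from a tetramethoxyarene. The chain C1–C2 bond comes from Pd-catalysed coupling of an (E)-alkenylalane with 2,3,5,6-tetramethoxybenzyl chloride; syn-methylalumination of a terminal alkyne sets the C2=C3 geometry, and the C2' methylidene comes from a ketone.
- Feature on which the route rests: quaternary C1' carries the C5–C4 ethylene tether that ends at sp2 C3 and is joined through C2' to the C3' methine. These atoms (C1', C5, C4, C3, C2', C3') are C4a, C4, C3, C2, C8a and C8 of a 4a,8-dimethyl-octalin-2-one whose C1–C8a bond has been cut; octalone C1 is chain C2.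
- Key disconnection: that C1–C8a bond, opened in the forward sense by Eschenmoser–Tanabe fragmentation of the octalone 1,8a-epoxide, which unveils the C2' ketone and the C3≡C2 alkyne in one operation.
- Ring order: ring B (the target's cyclohexane) comes from 2,6-dimethylcyclohexanone. Ring A is annulated (auxiliary-controlled Michael addition sets C1', aldol condensation closes the ring, C3' is equilibrated in the bicycle) and then cut open again. The quinone ring is carried in as 1,2,4,5-tetramethoxybenzene.

Key step: step 5

Remark on the chemistry: commercial 2,6-dimethylcyclohexanone (cis/trans mixture) is used as such, since both isomers give the same secondary enamine. Primed locants are those of the target's cyclohexane ring, chain locants C1–C5 count from the quinone, and octalone locants follow naphthalenone numbering.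

## Route

Step 1
Reactants: 1 2,6-dimethylcyclohexanone; 2 (S)-1-phenylethylamine
Product: 3 (S)-N-(2,6-dimethylcyclohexylidene)-1-phenylethanamine (imine, ring methines unassigned)
Conditions: TsOH·H2O (cat.), toluene, reflux, Dean–Stark
Reagents that add atoms: none
Why: Acid-catalysed imine formation with azeotropic removal of water; no stereocentre of the target is set, since the ring methines scramble through the imine–enamine equilibrium.

Step 2
Reactants: 3 imine; 4 methyl vinyl ketone
Product: 6 (2R)-2,6-dimethyl-2-(3-oxobutyl)cyclohexan-1-one (C6 epimer mixture), via Michael adduct imine 5 (not isolated)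
Conditions: THF, 40 °C; then 20% aq AcOH, rt
Reagents that add atoms: water, O
Why: Asymmetric Michael addition of a chiral imine through its more substituted secondary enamine tautomer (aza-ene-like, with internal N–H to carbon proton transfer), in which the enone should approach the enamine face anti to the phenyl group of the auxiliary and so set the quaternary carbon as R (the future C1'), after which mild acid hydrolysis frees the diketone and the auxiliary.

Step 3
Reactants: 6 diketone
Product: 8 (4aR,8R)-4a,8-dimethyl-4,4a,5,6,7,8-hexahydronaphthalen-2(3H)-one (methyl groups trans), via ketol 7 (not isolated)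
Conditions: NaOMe, MeOH, 60 °C, prolonged to equilibrate C8
Reagents that add atoms: none
Why: Intramolecular aldol condensation (6-enolendo-exo-trig addition of the methyl-ketone enolate to the ring carbonyl, then E1cB dehydration) closes ring A, and the same base reversibly deprotonates C8 through the extended dienolate, so the C8 methyl should settle equatorial and trans to the axial angular methyl, the cis epimer being penalised by a syn-diaxial methyl/methyl contact or by the less favourable chair of ring B; any residual cis epimer would be removed by chromatography.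

Step 4
Reactants: 8 octalone
Product: 9 1,8a-epoxide of 8, (4aR,8R)-1,8a-epoxy-4a,8-dimethyloctahydronaphthalen-2(1H)-one, oxygen cis to the 4a-methyl and trans to the 8-methyl
Conditions: 30% H2O2, aq NaOH, MeOH, 0 °C → rt
Reagents that add atoms: hydrogen peroxide, OO
Why: Weitz–Scheffer nucleophilic epoxidation (conjugate addition of hydroperoxide to C8a, then closure of the enolate on oxygen) should deliver oxygen mainly to the face syn to the angular methyl, as is usual for angularly methylated octalones, which sets C1 and C8a together; the minor face isomer need not be removed because both fragment to the same product in step 5.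

Step 5
Reactants: 9 epoxy ketone
Product: 11 (2R,6R)-2-(but-3-yn-1-yl)-2,6-dimethylcyclohexan-1-one (methyl groups trans), via tosylhydrazone 10 (not isolated)
Conditions: TsNHNH2, CH2Cl2/AcOH (1:1), −20 °C → rt
Reagents that add atoms: none
Why: The unhindered C2 carbonyl condenses with the sulfonyl hydrazide to hydrazone 10; loss of its N–H proton opens the epoxide at C1–O to a vinyl diazene bearing an alkoxide on C8a, and this alkoxide collapses to the ketone while the C1–C8a bond breaks and N2 and toluenesulfinate depart, leaving C2≡C1 as a terminal alkyne. This is an Eschenmoser–Tanabe fragmentation, and its closest known cases are the same reaction of angularly methylated octalone epoxides and of steroidal 4,5-epoxy-3-ketones to seco-alkynones. No ring is closed (ring A is opened) and no stereocentre is formed; C4a and C8 of the bicycle are carried over unchanged as C2 and C6 of 11. The step needs regioselective cleavage of C1–C8a, which the position of the epoxide dictates for either epoxide epimer. It also needs retention at C6, now α to a ketone whose cis and trans forms differ little in energy; the weakly acidic, cold medium and the hindered carbonyl should keep enolisation negligible.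

Step 6
Reactants: 11 alkynone
Product: 12 (1R,3R)-1-(but-3-yn-1-yl)-1,3-dimethyl-2-methylidenecyclohexane
Conditions: Zn, CH2Br2, TiCl4, THF (reagent pre-formed at 0–5 °C); then 11, CH2Cl2, 0 °C → rt; volatile product kept as a concentrated pentane solution
Reagents that add atoms: dibromomethane, BrCBr
Why: Takai–Lombardo methylenation, whose zinc/titanium gem-dimetallic methylene reagent is nucleophilic but hardly basic, so the hindered ketone should be converted into the exocyclic alkene without enolisation and therefore without loss of the adjacent C3' configuration; no stereocentre is formed.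

Step 7
Reactants: 13 1,2,4,5-tetramethoxybenzene
Product: 15 (2,3,5,6-tetramethoxyphenyl)methanol, via aryllithium 14 (not isolated)
Conditions: n-BuLi, TMEDA, THF, 0 °C; (CH2O)n, 0 °C → rt; H2O
Reagents that add atoms: paraformaldehyde (reacts as formaldehyde), C=O
Why: Directed ortho-lithiation at a ring hydrogen flanked by two methoxy groups (both ring positions are equivalent), followed by addition of the aryllithium to formaldehyde, gives the benzylic alcohol.

Step 8
Reactants: 15 benzylic alcohol
Product: 16 3-(chloromethyl)-1,2,4,5-tetramethoxybenzene (2,3,5,6-tetramethoxybenzyl chloride)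
Conditions: SOCl2, CH2Cl2, 0 °C → rt
Reagents that add atoms: thionyl chloride, O=S(Cl)Cl
Why: Chlorodehydroxylation of an electron-rich benzylic alcohol through its chlorosulfite; no stereocentre is involved.

Step 9
Reactants: 12 enyne; 16 benzylic chloride
Product: 18 3-[(2E)-5-[(1R,3R)-1,3-dimethyl-2-methylidenecyclohexyl]-3-methylpent-2-en-1-yl]-1,2,4,5-tetramethoxybenzene, via alkenylalane 17 (not isolated)
Conditions: AlMe3, Cp2ZrCl2 (cat.), CH2Cl2, 0 °C → rt; volatiles removed; 16, Pd(PPh3)4 (cat.), THF, rt; cold 1 M HCl
Reagents that add atoms: trimethylaluminium, C[Al](C)C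
Why: Zirconium-catalysed methylalumination (Negishi carboalumination) adds methyl and aluminium syn across the terminal alkyne with aluminium on the terminal carbon, and the zerovalent-palladium-catalysed cross-coupling of the resulting (E)-alkenylalane with the benzylic chloride proceeds with retention, so the C2=C3 bond should form as E; the 1,1-disubstituted exocyclic alkene is not carbometalated under these conditions.

Step 10
Reactants: 18 tetramethoxyarene
Product: 19 2,5-dimethoxy-3-[(2E)-5-[(1R,3R)-1,3-dimethyl-2-methylidenecyclohexyl]-3-methylpent-2-en-1-yl]cyclohexa-2,5-diene-1,4-dione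
Conditions: (NH4)2Ce(NO3)6, MeCN/H2O, 0 °C
Reagents that add atoms: water, O
Why: Oxidative demethylation of a para-dimethoxyarene by tetravalent cerium (arene radical cation, ipso attack of water, loss of methanol); the arene has a mirror plane through the chain-bearing carbon, so both para pairs give the same 2,5-dimethoxy-1,4-benzoquinone, and the isolated alkenes should survive the short, cold reaction.

Step 11
Reactants: 19 dimethoxyquinone
Product: 20 metachromin A, 2-hydroxy-5-methoxy-3-[(2E)-5-[(1R,3R)-1,3-dimethyl-2-methylidenecyclohexyl]-3-methylpent-2-en-1-yl]cyclohexa-2,5-diene-1,4-dione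
Conditions: KOH, MeOH/H2O, 0 °C → rt; then cold 1 M HCl to pH 3, immediate extraction
Reagents that add atoms: potassium hydroxide, [K+].[OH-]
Why: Addition–elimination of hydroxide on a vinylogous ester, in which the methoxy on the quinone carbon next to the side chain, flanked by a carbonyl and the alkylated carbon, is twisted out of conjugation and should be the more electrophilic one, while the hydroxyquinone anion formed is deactivated towards a second hydrolysis, as is usual for 3-alkyl-2,5-dimethoxybenzoquinones; no stereocentre is touched.

## Compound list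

1 | 2,6-dimethylcyclohexanone (cis/trans mixture) | CC1CCCC(C)C1=O | starting material
2 | (S)-1-phenylethylamine | C[C@H](N)c1ccccc1 | starting material
3 | (S)-N-(2,6-dimethylcyclohexylidene)-1-phenylethanamine | CC1CCCC(C)C1=N[C@@H](C)c1ccccc1 | intermediate
4 | methyl vinyl ketone | CC(=O)C=C | starting material
5 | Michael adduct imine, 4-[(1R)-1,3-dimethyl-2-[(S)-1-phenylethylimino]cyclohexyl]butan-2-one | C[C@H](N=C1C(C)CCC[C@]1(C)CCC(C)=O)c1ccccc1 | intermediate
6 | (2R)-2,6-dimethyl-2-(3-oxobutyl)cyclohexan-1-one (C6 epimer mixture) | O=C1C(C)CCC[C@]1(C)CCC(C)=O | intermediate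
7 | ketol, (4aR)-8a-hydroxy-4a,8-dimethyloctahydronaphthalen-2(1H)-one | O=C1CC2(O)C(C)CCC[C@]2(C)CC1 | intermediate
8 | (4aR,8R)-4a,8-dimethyl-4,4a,5,6,7,8-hexahydronaphthalen-2(3H)-one | O=C1C=C2[C@H](C)CCC[C@]2(C)CC1 | intermediate
9 | 1,8a-epoxide of 8, oxygen cis to the 4a-methyl | O=C1[C@H]2O[C@]23[C@H](C)CCC[C@]3(C)CC1 | intermediate
10 | 4-methylbenzenesulfonylhydrazone of 9 | Cc1ccc(cc1)S(=O)(=O)NN=C1[C@H]2O[C@]23[C@H](C)CCC[C@]3(C)CC1 | intermediate
11 | (2R,6R)-2-(but-3-yn-1-yl)-2,6-dimethylcyclohexan-1-one | O=C1[C@H](C)CCC[C@]1(C)CCC#C | intermediate
12 | (1R,3R)-1-(but-3-yn-1-yl)-1,3-dimethyl-2-methylidenecyclohexane | C=C1[C@H](C)CCC[C@]1(C)CCC#C | intermediate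
13 | 1,2,4,5-tetramethoxybenzene | COc1cc(OC)c(OC)cc1OC | starting material
14 | (2,3,5,6-tetramethoxyphenyl)lithium | [Li]c1c(OC)c(OC)cc(OC)c1OC | intermediate
15 | (2,3,5,6-tetramethoxyphenyl)methanol | OCc1c(OC)c(OC)cc(OC)c1OC | intermediate
16 | 3-(chloromethyl)-1,2,4,5-tetramethoxybenzene | ClCc1c(OC)c(OC)cc(OC)c1OC | intermediate
17 | (E)-alkenylalane, dimethyl[(1E)-4-[(1R,3R)-1,3-dimethyl-2-methylidenecyclohexyl]-2-methylbut-1-en-1-yl]alane | C=C1[C@H](C)CCC[C@]1(C)CC/C(C)=C/[Al](C)C | intermediate
18 | 3-[(2E)-5-[(1R,3R)-1,3-dimethyl-2-methylidenecyclohexyl]-3-methylpent-2-en-1-yl]-1,2,4,5-tetramethoxybenzene | C=C1[C@H](C)CCC[C@]1(C)CC/C(C)=C/Cc1c(OC)c(OC)cc(OC)c1OC | intermediate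
19 | 2,5-dimethoxy-3-[(2E)-5-[(1R,3R)-1,3-dimethyl-2-methylidenecyclohexyl]-3-methylpent-2-en-1-yl]cyclohexa-2,5-diene-1,4-dione | C=C1[C@H](C)CCC[C@]1(C)CC/C(C)=C/CC1=C(OC)C(=O)C=C(OC)C1=O | intermediate
20 | metachromin A | C=C1[C@H](C)CCC[C@]1(C)CC/C(C)=C/CC1=C(O)C(=O)C=C(OC)C1=O | target

## Step count

Total: 11 steps. Longest linear sequence: 9 steps (steps 1–6 and 9–11 from 2,6-dimethylcyclohexanone); the arene branch (steps 7 and 8) joins at step 9.

## Steps most likely to fail

1. Step 11. Hydroxide may attack the unhindered methoxy instead of, or as well as, the one next to the side chain, so regiocontrol could be poor or hydrolysis could run on to the dihydroxyquinone. The fallback fixes the position of the free hydroxyl at the arene stage. It sets out from 18: NaSEt in DMF at about 110 °C should cleave one of the two equivalent, twisted methoxy groups that flank the side chain (SN2 at methyl) to give the trimethoxyphenol F1. Ac2O in pyridine would convert it into the aryl acetate F2. (NH4)2Ce(NO3)6 in MeCN/H2O should then oxidise the remaining para-dimethoxy pair, the acetoxy-bearing carbon being the poorer site for ipso attack, to give the acetoxyquinone F3. K2CO3 in MeOH at 0 °C would remove the acetyl group, and the fallback comes back to the route at 20.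

2. Step 6. Methylene transfer to the doubly α-substituted carbonyl may stall, or the reagent may be consumed by the terminal alkyne. The fallback is a two-stage Peterson olefination setting out from 11: Me3SiCH2Li with CeCl3 in THF at −78 °C (excess, the alkyne C–H being restored on work-up) should add to the ketone without enolisation to give the β-hydroxysilane F4. KH in THF at 0 °C → rt would then effect syn-elimination, and the fallback comes back to the route at 12.

3. Step 5. Enolisation of the newly formed ketone could erode the C3' configuration, or the hindered hydrazone could decompose before it fragments. The fallback reaches the same alkynone by oxidative cleavage and C–C coupling, setting out from 8 and bypassing 9. RuCl3 (cat.) with NaIO4 in MeCN/CCl4/H2O at rt should cleave the enone C1=C8a bond with loss of C1 to give the keto acid F5. N-Hydroxyphthalimide and N,N'-diisopropylcarbodiimide in CH2Cl2 would give the N-acyloxyphthalimide ester F6. Its decarboxylative alkynylation with HC≡CZnCl under NiCl2·6H2O/2,2'-bipyridine catalysis in THF/DMF at rt would install the terminal alkyne under non-basic conditions, and the fallback comes back to the route at 11.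

## Further compounds

F1 | step 11 | 2-[(2E)-5-[(1R,3R)-1,3-dimethyl-2-methylidenecyclohexyl]-3-methylpent-2-en-1-yl]-3,4,6-trimethoxyphenol | C=C1[C@H](C)CCC[C@]1(C)CC/C(C)=C/Cc1c(O)c(OC)cc(OC)c1OC
F2 | step 11 | 2-[(2E)-5-[(1R,3R)-1,3-dimethyl-2-methylidenecyclohexyl]-3-methylpent-2-en-1-yl]-3,4,6-trimethoxyphenyl acetate | C=C1[C@H](C)CCC[C@]1(C)CC/C(C)=C/Cc1c(OC(C)=O)c(OC)cc(OC)c1OC
F3 | step 11 | 2-acetoxy-5-methoxy-3-[(2E)-5-[(1R,3R)-1,3-dimethyl-2-methylidenecyclohexyl]-3-methylpent-2-en-1-yl]cyclohexa-2,5-diene-1,4-dione | C=C1[C@H](C)CCC[C@]1(C)CC/C(C)=C/CC1=C(OC(C)=O)C(=O)C=C(OC)C1=O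
F4 | step 6 | (2R,6R)-2-(but-3-yn-1-yl)-2,6-dimethyl-1-[(trimethylsilyl)methyl]cyclohexan-1-ol (carbinol configuration unassigned) | C[Si](C)(C)CC1(O)[C@H](C)CCC[C@]1(C)CCC#C
F5 | step 5 | 3-[(1R,3R)-1,3-dimethyl-2-oxocyclohexyl]propanoic acid | O=C1[C@H](C)CCC[C@]1(C)CCC(=O)O
F6 | step 5 | 1,3-dioxoisoindolin-2-yl 3-[(1R,3R)-1,3-dimethyl-2-oxocyclohexyl]propanoate | O=C1[C@H](C)CCC[C@]1(C)CCC(=O)ON1C(=O)c2ccccc2C1=O
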